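**Retrosynthetic overview**

1. The last step is one hydrogenolysis that removes two benzyl ethers and one aryl bromide from the fully assembled flavanone.
2. Two disconnections are made in a single flask: O1–C2 (oxa-Michael closure of ring C) and C8–CH(Ph) (arylation of an ortho-quinone methide of the left aryl ring by ring A).
3. Enabling feature: C2 is beta to the C4 ketone and O1 on C8a is ortho to the acyl carbon C4a, so ring C is the oxa-Michael adduct of a 2'-hydroxychalcone. O1 is also the only ring A oxygen para to the C6 methyl, so ring A is bought as a 2-methylresorcinol ketone (5-O, 7-O present) and O1 is installed by ketone-directed C–H borylation/oxidation, which leaves it the only free phenol on ring A.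
4. Left aryl ring: 2,4,6-trihydroxytoluene is formylated, O-methylated para to the formyl group (the two ortho hydroxyls are hydrogen-bonded), blocked with bromine and treated with PhMgBr; the formyl carbon becomes the methine carbon.
5. Ring order: ring A, the left aryl ring and both phenyl rings come from commercial arenes; ring C is the only ring formed, last, in the key step.

Key step: step 8

Assumption: the sense of induction of the thiourea catalyst in step 8 is assigned by analogy only; if it proves opposite, the quinine-derived thiourea is used and nothing else changes.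

**Route**

Step 1
Reactants: 1 2,4,6-trihydroxytoluene
Product: 3 2,4,6-trihydroxy-3-methylbenzaldehyde, via iminium chloride 2 (not isolated)
Conditions: POCl3 (1.1 equiv), DMF, EtOAc, 0 °C to rt; then H2O, 50 °C
Reagents that add atoms: N,N-dimethylformamide CN(C)C=O; water O
Why: Vilsmeier–Haack formylation of the phloroglucinol ring, in which the two free ring carbons are equivalent by symmetry so only one aldehyde can form, and the formyl group deactivates the ring towards a second formylation.

Step 2
Reactants: 3 2,4,6-trihydroxy-3-methylbenzaldehyde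
Product: 4 2,6-dihydroxy-4-methoxy-3-methylbenzaldehyde
Conditions: MeI (1.05 equiv), K2CO3 (1.0 equiv), acetone, rt
Reagents that add atoms: iodomethane CI
Why: Williamson etherification under chelation control, since the two hydroxyls ortho to the formyl group are hydrogen-bonded to it and less acidic, so one equivalent of MeI should alkylate the para hydroxyl, which is the oxygen next to the ring methyl group.

Step 3
Reactants: 4 2,6-dihydroxy-4-methoxy-3-methylbenzaldehyde
Product: 5 3-bromo-2,6-dihydroxy-4-methoxy-5-methylbenzaldehyde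
Conditions: N-bromosuccinimide (1.0 equiv), MeCN, 0 °C
Reagents that add atoms: N-bromosuccinimide O=C1CCC(=O)N1Br
Why: electrophilic aromatic bromination at the only unsubstituted ring carbon, which installs a temporary block so that the quinone methide of step 8 cannot be captured by a ring of its own kind (the bromine leaves in step 9).

Step 4
Reactants: 5 3-bromo-2,6-dihydroxy-4-methoxy-5-methylbenzaldehyde; 6 phenylmagnesium bromide
Product: 7 4-bromo-2-[hydroxy(phenyl)methyl]-5-methoxy-6-methylbenzene-1,3-diol (racemic)
Conditions: 6 (3.3 equiv), THF, −40 to 0 °C; then aq. NH4Cl, 0 °C; crude 7 used at once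
Reagents that add atoms: none
Why: Grignard 1,2-addition to the aldehyde after deprotonation of both phenols (magnesium chelation keeps the carbonyl electrophilic), the new carbinol centre being left racemic on purpose because it becomes planar in the quinone methide of step 8.

Step 5
Reactants: 8 1-(2,4-dihydroxy-3-methylphenyl)ethanone
Product: 9 1-[2,4-bis(benzyloxy)-3-methylphenyl]ethanone
Conditions: BnBr (2.5 equiv), K2CO3 (3 equiv), DMF, 70 °C
Reagents that add atoms: benzyl bromide BrCc1ccccc1
Why: Williamson etherification of both phenols, with heating needed for the hydrogen-bonded hydroxyl between the acetyl and methyl groups.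

Step 6
Reactants: 9 1-[2,4-bis(benzyloxy)-3-methylphenyl]ethanone
Product: 11 1-[2,4-bis(benzyloxy)-6-hydroxy-3-methylphenyl]ethanone, via aryl boronate 10 (not isolated)
Conditions: [Ir(OMe)(cod)]2 (1.5 mol%), AsPh3 (6 mol%), bis(pinacolato)diboron (1.1 equiv), octane, 120 °C; then Me3NO (2 equiv), THF, rt; aq. work-up
Reagents that add atoms: trimethylamine N-oxide C[N+](C)(C)[O-] (oxygen of 11); bis(pinacolato)diboron CC1(C)OB(OC1(C)C)B1OC(C)(C)C(C)(C)O1 (boryl group of 10)
Why: ketone-directed iridium-catalysed ortho C–H borylation followed by oxidation of the C–B bond, in which the acetyl oxygen delivers the metal to the only ortho C–H bond and so places the new hydroxyl para to the ring methyl (the future O1), the amine N-oxide being chosen over alkaline peroxide to avoid a Dakin-type oxidation of the o-hydroxyaryl ketone.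

Step 7
Reactants: 11 1-[2,4-bis(benzyloxy)-6-hydroxy-3-methylphenyl]ethanone; 12 benzaldehyde
Product: 13 (E)-1-[2,4-bis(benzyloxy)-6-hydroxy-3-methylphenyl]-3-phenylprop-2-en-1-one
Conditions: 12 (1.5 equiv), KOH (50% aq.), EtOH, 0 °C to rt; then cold 1 M HCl to pH 5
Reagents that add atoms: none
Why: Claisen–Schmidt condensation (aldol addition, then E1cB dehydration) to the E-enone, the 2'-hydroxy-6'-alkoxychalcone being held as its phenoxide under strong base and isolated uncyclised after cold acidification.

Step 8
Reactants: 13 (E)-1-[2,4-bis(benzyloxy)-6-hydroxy-3-methylphenyl]-3-phenylprop-2-en-1-one; 7 4-bromo-2-[hydroxy(phenyl)methyl]-5-methoxy-6-methylbenzene-1,3-diol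
Product: 16 (2S)-5,7-bis(benzyloxy)-8-[(S)-(3-bromo-2,6-dihydroxy-4-methoxy-5-methylphenyl)(phenyl)methyl]-6-methyl-2-phenyl-2,3-dihydro-4H-chromen-4-one, via quinone methide 14 (not isolated), via benzhydryl chalcone 15 (not isolated)
Conditions: 13 (1.0 equiv), 7 (1.2 equiv, added over 2 h), 3,3'-bis(2,4,6-triisopropylphenyl)-1,1'-binaphthyl-2,2'-diyl hydrogen phosphate (10 mol%, the enantiomer that delivers the (S) methine of 15), 4 Å MS, CH2Cl2, 0 °C to rt; then 1-[3,5-bis(trifluoromethyl)phenyl]-3-[(9R)-6'-methoxycinchonan-9-yl]thiourea (25 mol%), −20 °C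
Reagents that add atoms: none
Why: The chiral phosphoric acid dehydrates 7 to the ortho-quinone methide 14 and, bound to it and to the 6'-hydroxyl of 13, lets the only unsubstituted carbon of ring A (the future C8) add to one face of the benzylidene carbon in a Friedel–Crafts-type 1,4-addition that gives 15 with the (S) methine; the cinchona thiourea then closes ring C by intramolecular oxa-Michael addition of the same phenol oxygen (O1) to the enone beta carbon (C2), the thiourea holding the carbonyl and the quinuclidine the phenol. The closest known reaction types are the phosphoric acid catalysed arylation of in situ ortho-quinone methides by phenols and naphthols to triarylmethanes, and the thiourea–tertiary amine catalysed asymmetric cyclisation of 2'-hydroxychalcones and their beta-keto ester analogues to flavanones. Ring C closes in the 6-endo-trig mode. The methine configuration is set by the phosphate and the C2 configuration by the thiourea catalyst, with the new C8 substituent as a possible matched or mismatched partner. Regiochemistry leaves no choice, because O1 is the only free hydroxyl on ring A (the 5- and 7-oxygens are benzyl ethers), ring A has one free carbon, and bromine blocks the only free carbon of the quinone methide ring. The order of events is secured by the catalysts, since the weak acid does not cyclise the chalcone, so C-arylation (which needs the free phenol) comes first, and the cold base-catalysed closure that follows is practically irreversible for a 6'-alkoxy chalcone.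

Step 9
Reactants: 16 (2S)-5,7-bis(benzyloxy)-8-[(S)-(3-bromo-2,6-dihydroxy-4-methoxy-5-methylphenyl)(phenyl)methyl]-6-methyl-2-phenyl-2,3-dihydro-4H-chromen-4-one
Product: 17 (2S)-8-[(S)-(2,6-dihydroxy-4-methoxy-3-methylphenyl)(phenyl)methyl]-5,7-dihydroxy-6-methyl-2-phenyl-2,3-dihydro-4H-chromen-4-one
Conditions: H2 (1 atm), Pd/C (10%), NaOAc (1.5 equiv), EtOAc/MeOH, rt
Reagents that add atoms: none
Why: catalytic hydrogenolysis should cleave both benzyl ethers and the aryl C–Br bond (NaOAc takes up HBr) under neutral conditions, where the C2–O1 alkyl aryl ether bond is much slower to cleave and neither stereocentre is touched.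

**Compound list**

1 | 2,4,6-trihydroxytoluene (2-methylbenzene-1,3,5-triol) | Cc1c(O)cc(O)cc1O | starting material
2 | N-[(2,4,6-trihydroxy-3-methylphenyl)methylidene]-N-methylmethanaminium chloride | C[N+](C)=Cc1c(O)cc(O)c(C)c1O.[Cl-] | intermediate
3 | 2,4,6-trihydroxy-3-methylbenzaldehyde | O=Cc1c(O)cc(O)c(C)c1O | intermediate
4 | 2,6-dihydroxy-4-methoxy-3-methylbenzaldehyde | COc1cc(O)c(C=O)c(O)c1C | intermediate
5 | 3-bromo-2,6-dihydroxy-4-methoxy-5-methylbenzaldehyde | COc1c(Br)c(O)c(C=O)c(O)c1C | intermediate
6 | phenylmagnesium bromide | Br[Mg]c1ccccc1 | starting material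
7 | 4-bromo-2-[hydroxy(phenyl)methyl]-5-methoxy-6-methylbenzene-1,3-diol (racemic) | COc1c(Br)c(O)c(C(O)c2ccccc2)c(O)c1C | intermediate
8 | 1-(2,4-dihydroxy-3-methylphenyl)ethanone | CC(=O)c1ccc(O)c(C)c1O | starting material
9 | 1-[2,4-bis(benzyloxy)-3-methylphenyl]ethanone | CC(=O)c1ccc(OCc2ccccc2)c(C)c1OCc1ccccc1 | intermediate
10 | 1-[2,4-bis(benzyloxy)-3-methyl-6-(4,4,5,5-tetramethyl-1,3,2-dioxaborolan-2-yl)phenyl]ethanone | CC(=O)c1c(B2OC(C)(C)C(C)(C)O2)cc(OCc2ccccc2)c(C)c1OCc1ccccc1 | intermediate
11 | 1-[2,4-bis(benzyloxy)-6-hydroxy-3-methylphenyl]ethanone | CC(=O)c1c(O)cc(OCc2ccccc2)c(C)c1OCc1ccccc1 | intermediate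
12 | benzaldehyde | O=Cc1ccccc1 | starting material
13 | (E)-1-[2,4-bis(benzyloxy)-6-hydroxy-3-methylphenyl]-3-phenylprop-2-en-1-one | O=C(/C=C/c1ccccc1)c1c(O)cc(OCc2ccccc2)c(C)c1OCc1ccccc1 | intermediate
14 | 6-benzylidene-2-bromo-5-hydroxy-3-methoxy-4-methylcyclohexa-2,4-dien-1-one | O=C1C(Br)=C(OC)C(C)=C(O)C1=Cc1ccccc1 | intermediate
15 | (E)-1-{2,4-bis(benzyloxy)-5-[(S)-(3-bromo-2,6-dihydroxy-4-methoxy-5-methylphenyl)(phenyl)methyl]-6-hydroxy-3-methylphenyl}-3-phenylprop-2-en-1-one | COc1c(Br)c(O)c([C@H](c2ccccc2)c2c(OCc4ccccc4)c(C)c(OCc4ccccc4)c(C(=O)/C=C/c4ccccc4)c2O)c(O)c1C | intermediate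
16 | (2S)-5,7-bis(benzyloxy)-8-[(S)-(3-bromo-2,6-dihydroxy-4-methoxy-5-methylphenyl)(phenyl)methyl]-6-methyl-2-phenyl-2,3-dihydro-4H-chromen-4-one | COc1c(Br)c(O)c([C@H](c2ccccc2)c2c(OCc4ccccc4)c(C)c(OCc4ccccc4)c3c2O[C@H](c2ccccc2)CC3=O)c(O)c1C | intermediate
17 | (2S)-8-[(S)-(2,6-dihydroxy-4-methoxy-3-methylphenyl)(phenyl)methyl]-5,7-dihydroxy-6-methyl-2-phenyl-2,3-dihydro-4H-chromen-4-one | COc1cc(O)c([C@H](c2ccccc2)c2c(O)c(C)c(O)c3c2O[C@H](c2ccccc2)CC3=O)c(O)c1C | target

**Step count and risks**

Total step count: 9. Longest linear sequence: 6 steps (steps 1, 2, 3, 4, 8, 9).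

Steps most likely to fail:

1. Step 8. The C–C bond formation may be slow or unselective because the reacting phenol is tied up in a hydrogen bond to the ketone; facial selectivity at the methine carbon may be poor; and the ring closure may suffer from a racemic background reaction or a mismatched pairing at C2. Fallback, from 13 back to 17, with the order of the two events reversed: 13 is cyclised alone with the same thiourea catalyst to (2S)-5,7-bis(benzyloxy)-6-methyl-2-phenyl-2,3-dihydro-4H-chromen-4-one F1. Hydrogenolysis (H2, Pd/C, EtOAc) then should give (2S)-5,7-dihydroxy-6-methyl-2-phenyl-2,3-dihydro-4H-chromen-4-one F2, whose free 7-hydroxyl next to C8 is a better handle for the phosphoric acid. Arylation of the quinone methide from 7 at C8 with the same phosphoric acid (enantiomer chosen for the drawn methine configuration) should give (2S)-8-[(S)-(3-bromo-2,6-dihydroxy-4-methoxy-5-methylphenyl)(phenyl)methyl]-5,7-dihydroxy-6-methyl-2-phenyl-2,3-dihydro-4H-chromen-4-one F3, and hydrodebromination (H2, Pd/C, NaOAc) should give 17.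

2. Step 6. Borylation may occur outside the directed position or at the acetyl methyl group, and turnover may be low because the acetyl group is twisted by the flanking benzyloxy group. Fallback, from 9 back to 11, by C–H oxygenation through a palladacycle instead of borylation: Pd(OCOCF3)2 (5 mol%), PhI(OCOCF3)2 (1.5 equiv), 1,2-dichloroethane, 80 °C should give 2-acetyl-3,5-bis(benzyloxy)-4-methylphenyl trifluoroacetate F4, and NaHCO3 in aqueous MeOH should cleave the ester to 11.

3. Step 4. Addition to the doubly deprotonated, electron-rich aldehyde may be incomplete, and the product may lose water to the quinone methide during work-up and oligomerise. Fallback, from 5 back to 7, through protected phenols: tert-butyldimethylsilyl triflate and 2,6-lutidine in CH2Cl2 should give 3-bromo-2,6-bis[(tert-butyldimethylsilyl)oxy]-4-methoxy-5-methylbenzaldehyde F5. Compound 6 (1.2 equiv, THF, −78 °C) then should add to the now ordinary aldehyde to give {3-bromo-2,6-bis[(tert-butyldimethylsilyl)oxy]-4-methoxy-5-methylphenyl}(phenyl)methanol F6, and Bu4NF buffered with AcOH (THF, 0 °C) should release 7 directly before use.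

**Further compounds**

F1 | step 8 | (2S)-5,7-bis(benzyloxy)-6-methyl-2-phenyl-2,3-dihydro-4H-chromen-4-one | Cc1c(OCc2ccccc2)cc2O[C@H](c3ccccc3)CC(=O)c2c1OCc1ccccc1
F2 | step 8 | (2S)-5,7-dihydroxy-6-methyl-2-phenyl-2,3-dihydro-4H-chromen-4-one | Cc1c(O)cc2O[C@H](c3ccccc3)CC(=O)c2c1O
F3 | step 8 | (2S)-8-[(S)-(3-bromo-2,6-dihydroxy-4-methoxy-5-methylphenyl)(phenyl)methyl]-5,7-dihydroxy-6-methyl-2-phenyl-2,3-dihydro-4H-chromen-4-one | COc1c(Br)c(O)c([C@H](c2ccccc2)c2c(O)c(C)c(O)c3c2O[C@H](c2ccccc2)CC3=O)c(O)c1C
F4 | step 6 | 2-acetyl-3,5-bis(benzyloxy)-4-methylphenyl trifluoroacetate | CC(=O)c1c(OC(=O)C(F)(F)F)cc(OCc2ccccc2)c(C)c1OCc1ccccc1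
F5 | step 4 | 3-bromo-2,6-bis[(tert-butyldimethylsilyl)oxy]-4-methoxy-5-methylbenzaldehyde | COc1c(Br)c(O[Si](C)(C)C(C)(C)C)c(C=O)c(O[Si](C)(C)C(C)(C)C)c1C
F6 | step 4 | {3-bromo-2,6-bis[(tert-butyldimethylsilyl)oxy]-4-methoxy-5-methylphenyl}(phenyl)methanol (racemic) | COc1c(Br)c(O[Si](C)(C)C(C)(C)C)c(C(O)c2ccccc2)c(O[Si](C)(C)C(C)(C)C)c1C
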